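Ring C is disconnected at O1–C2 and C3–C4. The atoms O1–C8a–C4a–C4 are read as the oxadiene of an ortho-quinone methide on the phloroglucinol ring A, and C2=C3 as the vinyl group of a ring B styrene whose 4'-oxygen polarises it head to tail. A 4-methoxy quinone methide, generated by a confined chiral acid from a bis-silylated 2,4,6-trihydroxybenzaldehyde and trimethyl orthoformate, should add to a 3-bromo-4,5-bis(silyloxy)styrene in one asymmetric [4+2] step that closes ring C, sets C2 as S and leaves C4 as a methyl ether, one oxidation below the ketone. Bromine holds C5' for prenylation after the cycloaddition.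

Key step: step 5

Assumption: the enantiomer of the chiral acid that gives the 2S series is identified in a first screen, and the route is written for it.

Step 1
Reactants: 1 2,4,6-trihydroxybenzaldehyde
Product: 2 2-hydroxy-4,6-bis(tert-butyldimethylsilyloxy)benzaldehyde
Conditions: TBSCl (2.1 equiv), imidazole (2.5 equiv), THF, 0 °C to rt
Reagents that add atoms: tert-butyldimethylsilyl chloride, CC(C)(C)[Si](C)(C)Cl
Why: Selective phenol silylation (silyl ether formation), in which the para phenol and one ortho phenol react while the last ortho phenol, locked in a hydrogen bond to the formyl oxygen, should stay free with a small excess of reagent.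

Step 2
Reactants: 3 5-bromovanillin
Product: 4 3-bromo-4,5-dihydroxybenzaldehyde
Conditions: AlCl3 (1.2 equiv), pyridine (4.5 equiv), CH2Cl2, reflux; then 2 M HCl
Reagents that add atoms: none
Why: Lewis acid mediated aryl methyl ether cleavage of a guaiacol, in which aluminium bound to the ortho phenoxide activates the methoxy group and pyridine removes the methyl group by SN2 attack, leaving the aldehyde and the aryl bromide untouched.

Step 3
Reactants: 4 3-bromo-4,5-dihydroxybenzaldehyde
Product: 5 3-bromo-4,5-bis(tert-butyldimethylsilyloxy)benzaldehyde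
Conditions: TBSCl (2.5 equiv), imidazole (5 equiv), DMAP (cat.), DMF, rt
Reagents that add atoms: tert-butyldimethylsilyl chloride, CC(C)(C)[Si](C)(C)Cl
Why: Silyl ether formation under Corey conditions, with excess reagent in DMF to drive silylation of the hindered oxygen next to bromine.

Step 4
Reactants: 5 3-bromo-4,5-bis(tert-butyldimethylsilyloxy)benzaldehyde
Product: 6 3-bromo-4,5-bis(tert-butyldimethylsilyloxy)styrene
Conditions: Ph3PCH3Br (1.3 equiv), NaN(SiMe3)2 (1.25 equiv), THF, 0 °C; then 5, -78 °C to rt
Reagents that add atoms: methyltriphenylphosphonium bromide, C[P+](c1ccccc1)(c1ccccc1)c1ccccc1.[Br-]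
Why: Wittig methylenation with a non-stabilised ylide made with a slight deficit of base, so that no free amide remains to attack the aryl silyl ethers.

Step 5
Reactants: 2 2-hydroxy-4,6-bis(tert-butyldimethylsilyloxy)benzaldehyde; 6 3-bromo-4,5-bis(tert-butyldimethylsilyloxy)styrene; 7 trimethyl orthoformate
Product: 10 (2S,4S)-2-[3-bromo-4,5-bis(tert-butyldimethylsilyloxy)phenyl]-5,7-bis(tert-butyldimethylsilyloxy)-4-methoxychroman (2,4-cis), via dimethyl acetal 8 (not isolated), via 4-methoxy ortho-quinone methide 9 (not isolated)
Conditions: 2 (1.0 equiv), 6 (1.3 equiv), 7 (1.5 equiv), chiral imidodiphosphorimidate acid (BINOL-derived, N-triflyl, bulky 3,3'-aryl groups; 5 mol %) of the sense that gives (2S,4S)-10, 5 Å MS, CH2Cl2, -40 °C; Et3N quench at -40 °C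
Reagents that add atoms: trimethyl orthoformate (7), COC(OC)OC
Why: Proposed new method: the acid turns the acetal 8 formed in the flask, by loss of methanol, into the O-protonated form of quinone methide 9, an oxocarbenium ion paired with the confined chiral imidodiphosphorimidate anion; the terminal carbon of styrene 6 (C3) attacks C4 and the phenol oxygen O1 then collapses onto the developing benzylic cation at C2, an asynchronous inverse-demand oxa-[4+2] cycloaddition that restores the aromaticity of ring A. The closest known reactions are the racemic Sc(OTf)3-catalysed union of salicylaldehydes, trimethyl orthoformate and styrenes to cis-4-methoxyflavans and the chiral phosphoric-acid-type catalysed [4+2] additions of ortho-quinone methides from ortho-hydroxybenzyl alcohols to styrenes, whereas an enantioselective reaction through the alkoxy-substituted ion is without precedent. Ring C is closed by intermolecular [4+2] annulation, the C3–C4 bond leading and the six-membered O1–C2 closure following. C2 is set by the styrene face that the pocket of the chiral anion presents to the bound cation (catalyst control, 2S with the proper antipode), and C4 follows from the endo placement of the aryl group over the oxadiene, which gives the 2,4-cis (4S) isomer. The step needs head-to-tail regiochemistry, face selectivity at C2 and freedom from Friedel–Crafts self-condensation: the 4'-silyloxy group stabilises positive charge at C2 and fixes the orientation, bromine in place of prenyl leaves the vinyl group as the only nucleophilic alkene, and the bulky silyl ethers screen the open positions of ring A. Any trans isomer should be removed here by chromatography, because only C2 survives to the target and a trans isomer with the same C4 configuration would be 2R.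

Step 6
Reactants: 10 (2S,4S)-2-[3-bromo-4,5-bis(tert-butyldimethylsilyloxy)phenyl]-5,7-bis(tert-butyldimethylsilyloxy)-4-methoxychroman; 11 prenylboronic acid pinacol ester
Product: 12 (2S,4S)-2-[3,4-bis(tert-butyldimethylsilyloxy)-5-(3-methylbut-2-en-1-yl)phenyl]-5,7-bis(tert-butyldimethylsilyloxy)-4-methoxychroman
Conditions: 11 (1.5 equiv), PdCl2(IPent)(3-chloropyridine) (3 mol %; IPent = 1,3-bis[2,6-di(3-pentyl)phenyl]imidazol-2-ylidene), 2 M aq K3PO4 (3 equiv), THF, 50 °C, degassed
Reagents that add atoms: prenylboronic acid pinacol ester (11), CC(C)=CCB1OC(C)(C)C(C)(C)O1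
Why: Suzuki–Miyaura coupling of the C5' aryl bromide with an allylic boronate, for which a very bulky N-heterocyclic carbene ligand is known to steer 3,3-disubstituted allylboronates to α-coupling (prenyl, not 1,1-dimethylallyl); it is placed before the C4 oxidation so that the aqueous base never meets a flavanone and cannot open ring C or epimerise C2.

Step 7
Reactants: 12 (2S,4S)-2-[3,4-bis(tert-butyldimethylsilyloxy)-5-(3-methylbut-2-en-1-yl)phenyl]-5,7-bis(tert-butyldimethylsilyloxy)-4-methoxychroman
Product: 14 (2S)-2-[3,4-bis(tert-butyldimethylsilyloxy)-5-(3-methylbut-2-en-1-yl)phenyl]-5,7-bis(tert-butyldimethylsilyloxy)chroman-4-one, via C4 methyl hemiketal 13 (not isolated)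
Conditions: DDQ (1.5 equiv), CH2Cl2/pH 7 phosphate buffer (10:1), 0 °C to rt
Reagents that add atoms: water, O
Why: DDQ oxidation of a benzylic methyl ether, in which hydride abstraction from C4 (activated by its methoxy group and the three oxygen substituents of ring A) gives an oxocarbenium ion that water captures as hemiketal 13, which loses methanol to the ketone; C2 takes no part and stays S.

Step 8
Reactants: 14 (2S)-2-[3,4-bis(tert-butyldimethylsilyloxy)-5-(3-methylbut-2-en-1-yl)phenyl]-5,7-bis(tert-butyldimethylsilyloxy)chroman-4-one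
Product: 15 sigmoidin B, (2S)-2-[3,4-dihydroxy-5-(3-methylbut-2-en-1-yl)phenyl]-5,7-dihydroxychroman-4-one
Conditions: TBAF (5 equiv), AcOH (6 equiv), THF, 0 °C, argon
Reagents that add atoms: none
Why: Fluoride-mediated cleavage of the four aryl silyl ethers, buffered with acetic acid so that neither phenoxide-triggered retro-oxa-Michael opening of ring C (the racemisation path of flavanones) nor acid-induced cyclisation of the prenyl group onto the 4'-phenol can occur.

Compound list
1 | 2,4,6-trihydroxybenzaldehyde | O=Cc1c(O)cc(O)cc1O | starting material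
2 | 2-hydroxy-4,6-bis(tert-butyldimethylsilyloxy)benzaldehyde | O=Cc1c(O)cc(O[Si](C)(C)C(C)(C)C)cc1O[Si](C)(C)C(C)(C)C | intermediate
3 | 5-bromovanillin | COc1cc(C=O)cc(Br)c1O | starting material
4 | 3-bromo-4,5-dihydroxybenzaldehyde | O=Cc1cc(O)c(O)c(Br)c1 | intermediate
5 | 3-bromo-4,5-bis(tert-butyldimethylsilyloxy)benzaldehyde | O=Cc1cc(Br)c(O[Si](C)(C)C(C)(C)C)c(O[Si](C)(C)C(C)(C)C)c1 | intermediate
6 | 3-bromo-4,5-bis(tert-butyldimethylsilyloxy)styrene | C=Cc1cc(Br)c(O[Si](C)(C)C(C)(C)C)c(O[Si](C)(C)C(C)(C)C)c1 | intermediate
7 | trimethyl orthoformate | COC(OC)OC | starting material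
8 | 2-(dimethoxymethyl)-3,5-bis(tert-butyldimethylsilyloxy)phenol (dimethyl acetal of 2) | COC(OC)c1c(O)cc(O[Si](C)(C)C(C)(C)C)cc1O[Si](C)(C)C(C)(C)C | intermediate (not isolated)
9 | (E)-6-(methoxymethylidene)-3,5-bis(tert-butyldimethylsilyloxy)cyclohexa-2,4-dien-1-one (4-methoxy ortho-quinone methide; reacts as its O-protonated ion pair, drawn E as a working geometry) | CO/C=C1/C(=O)C=C(O[Si](C)(C)C(C)(C)C)C=C1O[Si](C)(C)C(C)(C)C | intermediate (not isolated)
10 | (2S,4S)-2-[3-bromo-4,5-bis(tert-butyldimethylsilyloxy)phenyl]-5,7-bis(tert-butyldimethylsilyloxy)-4-methoxychroman (2,4-cis) | Brc1cc([C@@H]2C[C@H](OC)c3c(O[Si](C)(C)C(C)(C)C)cc(O[Si](C)(C)C(C)(C)C)cc3O2)cc(O[Si](C)(C)C(C)(C)C)c1O[Si](C)(C)C(C)(C)C | intermediate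
11 | prenylboronic acid pinacol ester | CC(C)=CCB1OC(C)(C)C(C)(C)O1 | starting material
12 | (2S,4S)-2-[3,4-bis(tert-butyldimethylsilyloxy)-5-(3-methylbut-2-en-1-yl)phenyl]-5,7-bis(tert-butyldimethylsilyloxy)-4-methoxychroman | CC(C)=CCc1cc([C@@H]2C[C@H](OC)c3c(O[Si](C)(C)C(C)(C)C)cc(O[Si](C)(C)C(C)(C)C)cc3O2)cc(O[Si](C)(C)C(C)(C)C)c1O[Si](C)(C)C(C)(C)C | intermediate
13 | (2S)-2-[3,4-bis(tert-butyldimethylsilyloxy)-5-(3-methylbut-2-en-1-yl)phenyl]-5,7-bis(tert-butyldimethylsilyloxy)-4-methoxychroman-4-ol (methyl hemiketal, both C4 epimers) | CC(C)=CCc1cc([C@@H]2CC(O)(OC)c3c(O[Si](C)(C)C(C)(C)C)cc(O[Si](C)(C)C(C)(C)C)cc3O2)cc(O[Si](C)(C)C(C)(C)C)c1O[Si](C)(C)C(C)(C)C | intermediate (not isolated)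
14 | (2S)-2-[3,4-bis(tert-butyldimethylsilyloxy)-5-(3-methylbut-2-en-1-yl)phenyl]-5,7-bis(tert-butyldimethylsilyloxy)chroman-4-one | CC(C)=CCc1cc([C@@H]2CC(=O)c3c(O[Si](C)(C)C(C)(C)C)cc(O[Si](C)(C)C(C)(C)C)cc3O2)cc(O[Si](C)(C)C(C)(C)C)c1O[Si](C)(C)C(C)(C)C | intermediate
15 | sigmoidin B, (2S)-2-[3,4-dihydroxy-5-(3-methylbut-2-en-1-yl)phenyl]-5,7-dihydroxychroman-4-one | CC(C)=CCc1cc([C@@H]2CC(=O)c3c(O)cc(O)cc3O2)cc(O)c1O | target

Total step count: 8. Longest linear sequence: 7 steps (3 to 15 through steps 2, 3, 4, 5, 6, 7 and 8).

Steps most likely to fail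

Step 5. The chiral ion pair may give too little face selectivity at C2, or acid-driven self-condensation of the electron-rich ring A and partial silyl loss may outrun the cycloaddition. The fallback sets out from 2, 6 and 7 and runs the union as the established racemic process with Sc(OTf)3 (10 mol %) in CH2Cl2 at rt. This should give the racemate made of 10 and its mirror image, the (2R,4R)-2-[3-bromo-4,5-bis(tert-butyldimethylsilyloxy)phenyl]-5,7-bis(tert-butyldimethylsilyloxy)-4-methoxychroman F1. The enantiomers are then separated by preparative chromatography on a chiral stationary phase (supercritical CO2 with an alcohol modifier), and the (2S,4S) component comes back to the route at 10.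

Step 6. The allyl fragment may couple through its γ-carbon and give the 1,1-dimethylallyl isomer, or the aqueous base may strip aryl silyl ethers. The fallback sets out from 10 and uses a base-free Stille allylation with allyltributylstannane and Pd(PPh3)4 in toluene at 100 °C. This should give (2S,4S)-2-[3-allyl-4,5-bis(tert-butyldimethylsilyloxy)phenyl]-5,7-bis(tert-butyldimethylsilyloxy)-4-methoxychroman F2; the unsubstituted allyl group couples to the same product through either terminus. Cross-metathesis of F2 with excess 2-methyl-2-butene and the second-generation Grubbs catalyst RuCl2(=CHPh)(H2IMes)(PCy3) in CH2Cl2 at 40 °C then installs the prenyl terminus and comes back to the route at 12.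

Step 7. DDQ may abstract hydride from the benzylic-allylic methylene of the prenyl group, or the C4 cation may lose a proton and be oxidised further towards the flavone, which would destroy C2. The fallback sets out from 12 and replaces the hydride abstraction by solvolysis: PPTS in THF/water at rt ionises the very labile C4 methyl ether and water should give (2S)-2-[3,4-bis(tert-butyldimethylsilyloxy)-5-(3-methylbut-2-en-1-yl)phenyl]-5,7-bis(tert-butyldimethylsilyloxy)chroman-4-ol F3 as a mixture of C4 epimers. Dess–Martin periodinane with NaHCO3 in CH2Cl2 oxidises both epimers to the ketone and comes back to the route at 14.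

Further compounds
F1 | step 5 | (2R,4R)-2-[3-bromo-4,5-bis(tert-butyldimethylsilyloxy)phenyl]-5,7-bis(tert-butyldimethylsilyloxy)-4-methoxychroman (mirror image of 10, formed with 10 as the racemate) | Brc1cc([C@H]2C[C@@H](OC)c3c(O[Si](C)(C)C(C)(C)C)cc(O[Si](C)(C)C(C)(C)C)cc3O2)cc(O[Si](C)(C)C(C)(C)C)c1O[Si](C)(C)C(C)(C)C
F2 | step 6 | (2S,4S)-2-[3-allyl-4,5-bis(tert-butyldimethylsilyloxy)phenyl]-5,7-bis(tert-butyldimethylsilyloxy)-4-methoxychroman | C=CCc1cc([C@@H]2C[C@H](OC)c3c(O[Si](C)(C)C(C)(C)C)cc(O[Si](C)(C)C(C)(C)C)cc3O2)cc(O[Si](C)(C)C(C)(C)C)c1O[Si](C)(C)C(C)(C)C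
F3 | step 7 | (2S)-2-[3,4-bis(tert-butyldimethylsilyloxy)-5-(3-methylbut-2-en-1-yl)phenyl]-5,7-bis(tert-butyldimethylsilyloxy)chroman-4-ol (both C4 epimers) | CC(C)=CCc1cc([C@@H]2CC(O)c3c(O[Si](C)(C)C(C)(C)C)cc(O[Si](C)(C)C(C)(C)C)cc3O2)cc(O[Si](C)(C)C(C)(C)C)c1O[Si](C)(C)C(C)(C)C
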